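## Retrosynthetic overview

1. **Feature.** Ring B is a hexasubstituted phloroglucinol: C1' carries the CH2 bridge, C2'/C4'/C6' carry OH, C3' isobutyryl, C5' prenyl. One CH2 ties it to C2 of the dearomatised ring A. A C1'-CH2-C2 link made from two ring nucleophiles and a one-carbon unit swaps partners, so ring B is grown on the bridge carbon itself.
2. 36 <= fluoride deprotection of phenol 35 <= Danheiser benzannulation of cyclobutenone 30 (ring A on its C4 methylene) with siloxyalkyne 27. Alkyne 27 brings C3' with the isobutyryl group masked as its silyl enol ether. Bonds C2'-C3' and C4'-C5' form, then a 6-pi closure makes C1'-C2'.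
3. 30 <= [2+2] of the ketene from ring-A propanoic acid 16 with prenyl siloxyalkyne 21 (C1'-C6' bond).
4. 16 <= C2 iodination and Negishi coupling of dienone 11 <= Birch reduction, C4 acylation and bis-allylic oxidation of a 4-methylresorcinol diether, then resolution.
5. Ring order: ring A first (from the arene), the four-membered ring as a relay, ring B last.

Key step: step 16

**Remark on the chemistry.** The two ring flanks of C4 differ only in CH3 against CH2, three bonds away. No reagent-controlled construction of this centre can be defended, so it is secured by resolution. The parent siloxyethyne is avoided because lithium ethynolate is expected to silylate on carbon.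

**Abbreviations.**
- prenyl = 3-methylbut-2-en-1-yl
- TMSE = 2-(trimethylsilyl)ethyl
- TIPS = triisopropylsilyl
- TBS = tert-butyldimethylsilyl
- Ring A numbering: C1 (C=O), C2 (bridge), C3 (O), C4 (quaternary), C5 (O), C6 (CH3)
- RA = (S)-4-isobutyryl-6-methyl-1-oxo-4-prenyl-3,5-bis(TMSE-oxy)cyclohexa-2,5-dien-2-yl

## Route

Step 1
Reactants: 1 4-methylresorcinol
Product: 2 2,4-bis[2-(trimethylsilyl)ethoxy]toluene
Conditions: Me3SiCH2CH2OH (2.4 equiv), PPh3, DIAD, THF, 0 °C to rt
Reagents that add atoms: 2-(trimethylsilyl)ethanol, OCC[Si](C)(C)C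
Why: Double Mitsunobu etherification of phenols with a primary alcohol is routine, and it gives alkyl-type ethers that survive organolithiums and dissolving metal yet leave with fluoride at the end.

Step 2
Reactants: 2 2,4-bis[2-(trimethylsilyl)ethoxy]toluene; 3 prenyl bromide
Product: 5 2,4-bis[2-(trimethylsilyl)ethoxy]-3-prenyltoluene, via aryllithium 4 (not isolated)
Conditions: n-BuLi, TMEDA, THF, 0 °C to rt; then 3, -78 °C to rt
Reagents that add atoms: none
Why: Directed ortho-metalation removes the proton between the two alkoxy groups (the future C4), and the aryllithium displaces the allylic bromide at its primary carbon.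

Step 3
Reactants: 5 2,4-bis[2-(trimethylsilyl)ethoxy]-3-prenyltoluene
Product: 6 rac-2-methyl-6-prenyl-1,5-bis(TMSE-oxy)cyclohexa-1,4-diene
Conditions: Li, NH3(l), THF, t-BuOH, -78 to -33 °C; solid NH4Cl
Reagents that add atoms: none
Why: Birch reduction of a resorcinol diether protonates the carbon between the alkoxy groups and the one para to it, so both oxygens stay on double bonds and the isolated prenyl alkene is untouched; the C4-H centre is racemic and is erased in step 4.

Step 4
Reactants: 6 rac-2-methyl-6-prenyl-1,5-bis(TMSE-oxy)cyclohexa-1,4-diene; 7 isobutyryl chloride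
Product: 9 rac-1-[3-methyl-1-prenyl-2,6-bis(TMSE-oxy)cyclohexa-2,5-dien-1-yl]-2-methylpropan-1-one, via cyclohexadienyllithium 8 (not isolated)
Conditions: s-BuLi, THF, -78 to -40 °C; cannulated into 7, THF, -78 °C
Reagents that add atoms: none
Why: The doubly allylic C4-H is the only acidic proton, the cyclohexadienyl anion reacts at its central carbon as in Birch alkylations, and C-acylation gives a ketone too hindered for a second addition; the quaternary centre forms racemic.

Step 5
Reactants: 9 rac-1-[3-methyl-1-prenyl-2,6-bis(TMSE-oxy)cyclohexa-2,5-dien-1-yl]-2-methylpropan-1-one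
Product: 10 rac-4-isobutyryl-2-methyl-4-prenyl-3,5-bis(TMSE-oxy)cyclohexa-2,5-dien-1-one
Conditions: t-BuOOH, (C5H5NH)2Cr2O7, Celite, benzene, rt
Reagents that add atoms: tert-butyl hydroperoxide, CC(C)(C)OO
Why: Bis-allylic oxidation of 6,6-disubstituted 1-alkoxycyclohexa-1,4-dienes with this reagent pair is an established route to 4,4-disubstituted cyclohexadienones, the doubly activated ring CH2 reacts ahead of the prenyl allylic positions, and the enol ethers are fixed in the cross-conjugated 3,5-pattern.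

Step 6
Reactants: 10 rac-4-isobutyryl-2-methyl-4-prenyl-3,5-bis(TMSE-oxy)cyclohexa-2,5-dien-1-one
Product: 11 (R)-4-isobutyryl-2-methyl-4-prenyl-3,5-bis(TMSE-oxy)cyclohexa-2,5-dien-1-one
Conditions: preparative SFC, immobilised amylose tris(3,5-dimethylphenylcarbamate), CO2/2-propanol
Reagents that add atoms: none
Why: Chromatographic resolution on a polysaccharide phase selects the C4 configuration, and the fraction to keep is identified by anomalous-dispersion X-ray analysis of iodide 13 made from each fraction; the descriptor changes to S once C2 is substituted, with the same spatial arrangement.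

Step 7
Reactants: 11 (R)-4-isobutyryl-2-methyl-4-prenyl-3,5-bis(TMSE-oxy)cyclohexa-2,5-dien-1-one
Product: 13 (S)-2-iodo-4-isobutyryl-6-methyl-4-prenyl-3,5-bis(TMSE-oxy)cyclohexa-2,5-dien-1-one, via vinyllithium 12 (not isolated)
Conditions: LiN(iPr)2, THF, -78 °C; I2, -78 °C
Reagents that add atoms: iodine, I-I
Why: Alkoxy-assisted alpha-lithiation of the vinylic C2-H of a vinylogous ester is faster than enolisation of the buried isobutyryl methine, and iodine traps the vinyllithium without touching C4.

Step 8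
Reactants: 13 (S)-2-iodo-4-isobutyryl-6-methyl-4-prenyl-3,5-bis(TMSE-oxy)cyclohexa-2,5-dien-1-one; 14 (3-ethoxy-3-oxopropyl)zinc bromide
Product: 15 ethyl 3-(RA)propanoate
Conditions: Pd2(dba)3 (2.5 mol %), P(2-furyl)3 (10 mol %), THF, rt to 40 °C
Reagents that add atoms: none
Why: Negishi coupling of alpha-iodoenones with alkylzinc halides is known, the zinc homoenolate does not add to ketones, and 4-allyl-type cyclohexadienones of this kind tolerate zerovalent palladium.

Step 9
Reactants: 15 ethyl 3-(RA)propanoate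
Product: 16 3-(RA)propanoic acid
Conditions: Me3SnOH, ClCH2CH2Cl, 70 °C; cold 0.1 M HCl wash
Reagents that add atoms: trimethyltin hydroxide, C[Sn](C)(C)O
Why: Trimethyltin hydroxide cleaves unhindered esters under near-neutral conditions and so avoids hydroxide attack on the C4 isobutyryl group, whose loss would aromatise ring A.

Step 10
Reactants: 3 prenyl bromide; 17 ethynylmagnesium bromide
Product: 18 5-methylhex-4-en-1-yne
Conditions: CuCl (5 mol %), THF, 0 to 45 °C
Reagents that add atoms: none
Why: Copper-catalysed coupling of an alkynyl Grignard reagent with an allylic bromide at the primary carbon is the standard way to skipped enynes.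

Step 11
Reactants: 18 5-methylhex-4-en-1-yne
Product: 21 triisopropyl[(5-methylhex-4-en-1-yn-1-yl)oxy]silane, via lithium acetylide 19 (not isolated), via lithium ynolate 20 (not isolated)
Conditions: n-BuLi, THF, -78 °C; t-BuOOLi (from t-BuOOH and LiN(SiMe3)2), -78 to 0 °C; TIPSOTf, -78 to 0 °C
Reagents that add atoms: tert-butyl hydroperoxide, CC(C)(C)OO; triisopropylsilyl triflate, CC(C)[Si](OS(=O)(=O)C(F)(F)F)(C(C)C)C(C)C
Why: Oxygenation of a lithium acetylide by lithium tert-butyl peroxide gives the ynolate, which a bulky silyl triflate traps on oxygen when the carbon end is substituted.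

Step 12
Reactants: 22 4-methylpent-1-yn-3-ol (racemic)
Product: 23 4-methylpent-1-yn-3-one
Conditions: activated MnO2, CH2Cl2, rt
Reagents that add atoms: none
Why: Manganese dioxide oxidises propargylic alcohols to ynones without touching the terminal alkyne.

Step 13
Reactants: 23 4-methylpent-1-yn-3-one
Product: 24 tert-butyldimethyl[(4-methylpent-3-en-1-yn-3-yl)oxy]silane
Conditions: TBSOTf, CH2Cl2, -78 °C; Et3N added slowly, to 0 °C
Reagents that add atoms: tert-butyldimethylsilyl triflate, CC(C)(C)[Si](C)(C)OS(=O)(=O)C(F)(F)F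
Why: Soft enolisation can only take the isopropyl methine, so a single enol silane without E/Z isomers results, and prior silyl activation keeps the amine from adding to the ynone.

Step 14
Reactants: 24 tert-butyldimethyl[(4-methylpent-3-en-1-yn-3-yl)oxy]silane
Product: 27 3-(tert-butyldimethylsiloxy)-4-methyl-1-(triisopropylsiloxy)pent-3-en-1-yne, via lithium acetylide 25 (not isolated), via lithium ynolate 26 (not isolated)
Conditions: n-BuLi, THF, -78 °C; t-BuOOLi (from t-BuOOH and LiN(SiMe3)2), -78 to 0 °C; TIPSOTf, -78 to 0 °C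
Reagents that add atoms: tert-butyl hydroperoxide, CC(C)(C)OO; triisopropylsilyl triflate, CC(C)[Si](OS(=O)(=O)C(F)(F)F)(C(C)C)C(C)C
Why: This is the same acetylide oxygenation and O-silylation as in step 11, and the hindered TBS enol ether tolerates the short cold exposure to the lithium reagents.

Step 15
Reactants: 16 3-(RA)propanoic acid; 21 triisopropyl[(5-methylhex-4-en-1-yn-1-yl)oxy]silane
Product: 30 4-[(RA)methyl]-2-prenyl-3-(triisopropylsiloxy)cyclobut-2-en-1-one (both C4 epimers), via acid chloride 28 (not isolated), via ketene 29 (not isolated)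
Conditions: 1-chloro-N,N,2-trimethylprop-1-en-1-amine, CH2Cl2, 0 °C; added over 4 h to 21 (2 equiv), Et3N, CH2Cl2, 35 °C
Reagents that add atoms: none
Why: The chloroenamine makes the acid chloride without acid, Et3N dehydrochlorinates it to the monoalkylketene, and the excess siloxyalkyne captures it in a ketene-ynol ether [2+2] with the prenyl-bearing carbon bonding to the ketene carbonyl; the new cyclobutenone C4 centre forms as both epimers, which converge in step 16.

Step 16
Reactants: 30 4-[(RA)methyl]-2-prenyl-3-(triisopropylsiloxy)cyclobut-2-en-1-one; 27 3-(tert-butyldimethylsiloxy)-4-methyl-1-(triisopropylsiloxy)pent-3-en-1-yne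
Product: 35 ring-B phenol (C1' CH2-RA; C2' OH; C3' 1-(TBS-oxy)-2-methylprop-1-enyl; C4' OTIPS; C5' prenyl; C6' OTIPS), via vinylketene 31 (not isolated), via 4-vinylcyclobutenone 32 (not isolated), via dienylketene 33 (not isolated), via cyclohexadienone 34 (not isolated)
Conditions: 27 (2.5 equiv), toluene, sealed tube, 80 °C then 110 °C, argon
Reagents that add atoms: none
Why: Heating opens 30 by conrotatory 4-pi cleavage of its C1-C4 bond (the CH2-RA group turning outward) to vinylketene 31, the nucleophilic carbon of 27 that carries the masked isobutyryl group adds to the ketene carbonyl carbon (C2'-C3'), and the ketene alpha-carbon closes on the siloxy-bearing carbon (C4'-C5') to give 4-vinylcyclobutenone 32. Compound 32 opens again, reversibly, to dienylketene 33, and ring B closes by thermal disrotatory 6-pi electrocyclisation between C1' and C2' to cyclohexadienone 34, which tautomerises to phenol 35. This is the Danheiser benzannulation in its cyclobutenone plus siloxyalkyne form, the known route to resorcinol and phloroglucinol ethers, applied here to a 3-siloxycyclobutenone. No stereocentre is created: both C4 epimers of 30 and both epimers of 32 funnel into the same arene, and C4 of ring A is a spectator that cannot enolise. The selectivity needed is the orientation of ketene and ynol ether, and the polarity imposed by the two siloxy groups secures it, so the three oxygens fall 1,3,5; since bridge, prenyl and acyl carbon then fill the alternate positions, even a direct six-ring closure of the zwitterion leads to the same triol after step 17. Ring A stays inert because both enols are alkyl ethers held in the cross-conjugated dienone, where the C4 acyl group has no adjacent carbonyl oxygen or diene terminus to migrate to.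

Step 17
Reactants: 35 ring-B phenol
Product: 36 target CNP0191741.1, (S) at C4 of ring A
Conditions: Bu4NF (12 equiv), AcOH (6 equiv), THF, 0 °C to rt, argon; pH 5 phosphate buffer
Reagents that add atoms: none
Why: Fluoride cleaves the aryl TIPS ethers and the TBS enol ether (which becomes the C3' isobutyryl ketone) and triggers beta-elimination of ethene from the two TMSE vinylogous esters, while the acetic acid buffer keeps phenoxides protonated and so suppresses retro-Claisen loss of the C4 acyl group and base-induced exchange of the methylene bridge; C4 is untouched.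

## Compound list

1 | 4-methylresorcinol | Cc1ccc(O)cc1O | starting material
2 | 2,4-bis[2-(trimethylsilyl)ethoxy]toluene | Cc1ccc(OCC[Si](C)(C)C)cc1OCC[Si](C)(C)C | intermediate
3 | prenyl bromide | CC(C)=CCBr | starting material
4 | 3-lithio derivative of 2 | Cc1ccc(OCC[Si](C)(C)C)c([Li])c1OCC[Si](C)(C)C | intermediate
5 | 2,4-bis[2-(trimethylsilyl)ethoxy]-3-prenyltoluene | Cc1ccc(OCC[Si](C)(C)C)c(CC=C(C)C)c1OCC[Si](C)(C)C | intermediate
6 | rac-2-methyl-6-prenyl-1,5-bis(TMSE-oxy)cyclohexa-1,4-diene | CC1=C(OCC[Si](C)(C)C)C(CC=C(C)C)C(OCC[Si](C)(C)C)=CC1 | intermediate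
7 | isobutyryl chloride | CC(C)C(=O)Cl | starting material
8 | 6-lithio derivative of 6 | CC1=C(OCC[Si](C)(C)C)C([Li])(CC=C(C)C)C(OCC[Si](C)(C)C)=CC1 | intermediate
9 | rac-1-[3-methyl-1-prenyl-2,6-bis(TMSE-oxy)cyclohexa-2,5-dien-1-yl]-2-methylpropan-1-one | CC1=C(OCC[Si](C)(C)C)C(CC=C(C)C)(C(=O)C(C)C)C(OCC[Si](C)(C)C)=CC1 | intermediate
10 | rac-4-isobutyryl-2-methyl-4-prenyl-3,5-bis(TMSE-oxy)cyclohexa-2,5-dien-1-one | O=C1C=C(OCC[Si](C)(C)C)C(CC=C(C)C)(C(=O)C(C)C)C(OCC[Si](C)(C)C)=C1C | intermediate
11 | (R)-4-isobutyryl-2-methyl-4-prenyl-3,5-bis(TMSE-oxy)cyclohexa-2,5-dien-1-one | O=C1C=C(OCC[Si](C)(C)C)[C@@](CC=C(C)C)(C(=O)C(C)C)C(OCC[Si](C)(C)C)=C1C | intermediate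
12 | C2-lithio derivative of 11 | O=C1C([Li])=C(OCC[Si](C)(C)C)[C@@](CC=C(C)C)(C(=O)C(C)C)C(OCC[Si](C)(C)C)=C1C | intermediate
13 | (S)-2-iodo-4-isobutyryl-6-methyl-4-prenyl-3,5-bis(TMSE-oxy)cyclohexa-2,5-dien-1-one | O=C1C(I)=C(OCC[Si](C)(C)C)[C@@](CC=C(C)C)(C(=O)C(C)C)C(OCC[Si](C)(C)C)=C1C | intermediate
14 | (3-ethoxy-3-oxopropyl)zinc bromide | CCOC(=O)CC[Zn]Br | starting material
15 | ethyl 3-(RA)propanoate | CCOC(=O)CCC1=C(OCC[Si](C)(C)C)[C@@](CC=C(C)C)(C(=O)C(C)C)C(OCC[Si](C)(C)C)=C(C)C1=O | intermediate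
16 | 3-(RA)propanoic acid | OC(=O)CCC1=C(OCC[Si](C)(C)C)[C@@](CC=C(C)C)(C(=O)C(C)C)C(OCC[Si](C)(C)C)=C(C)C1=O | intermediate
17 | ethynylmagnesium bromide | C#C[Mg]Br | starting material
18 | 5-methylhex-4-en-1-yne | C#CCC=C(C)C | intermediate
19 | lithium acetylide of 18 | [Li]C#CCC=C(C)C | intermediate
20 | lithium 5-methylhex-4-en-1-yn-1-olate | [Li]OC#CCC=C(C)C | intermediate
21 | triisopropyl[(5-methylhex-4-en-1-yn-1-yl)oxy]silane | CC(C)=CCC#CO[Si](C(C)C)(C(C)C)C(C)C | intermediate
22 | 4-methylpent-1-yn-3-ol (racemic) | C#CC(O)C(C)C | starting material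
23 | 4-methylpent-1-yn-3-one | C#CC(=O)C(C)C | intermediate
24 | tert-butyldimethyl[(4-methylpent-3-en-1-yn-3-yl)oxy]silane | C#CC(O[Si](C)(C)C(C)(C)C)=C(C)C | intermediate
25 | lithium acetylide of 24 | [Li]C#CC(O[Si](C)(C)C(C)(C)C)=C(C)C | intermediate
26 | lithium ynolate from 25 | [Li]OC#CC(O[Si](C)(C)C(C)(C)C)=C(C)C | intermediate
27 | 3-(tert-butyldimethylsiloxy)-4-methyl-1-(triisopropylsiloxy)pent-3-en-1-yne | CC(C)=C(O[Si](C)(C)C(C)(C)C)C#CO[Si](C(C)C)(C(C)C)C(C)C | intermediate
28 | 3-(RA)propanoyl chloride | ClC(=O)CCC1=C(OCC[Si](C)(C)C)[C@@](CC=C(C)C)(C(=O)C(C)C)C(OCC[Si](C)(C)C)=C(C)C1=O | intermediate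
29 | 3-(RA)prop-1-en-1-one (ketene) | O=C=CCC1=C(OCC[Si](C)(C)C)[C@@](CC=C(C)C)(C(=O)C(C)C)C(OCC[Si](C)(C)C)=C(C)C1=O | intermediate
30 | 4-[(RA)methyl]-2-prenyl-3-(triisopropylsiloxy)cyclobut-2-en-1-one, both C4 epimers | O=C1C(CC=C(C)C)=C(O[Si](C(C)C)(C(C)C)C(C)C)C1CC2=C(OCC[Si](C)(C)C)[C@@](CC=C(C)C)(C(=O)C(C)C)C(OCC[Si](C)(C)C)=C(C)C2=O | intermediate
31 | vinylketene from 30 | O=C=C(CC=C(C)C)/C(O[Si](C(C)C)(C(C)C)C(C)C)=C/CC1=C(OCC[Si](C)(C)C)[C@@](CC=C(C)C)(C(=O)C(C)C)C(OCC[Si](C)(C)C)=C(C)C1=O | intermediate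
32 | 4-vinylcyclobutenone from 31 and 27, both epimers at the ring quaternary carbon | O=C1C(C(O[Si](C)(C)C(C)(C)C)=C(C)C)=C(O[Si](C(C)C)(C(C)C)C(C)C)C1(CC=C(C)C)/C(O[Si](C(C)C)(C(C)C)C(C)C)=C/CC2=C(OCC[Si](C)(C)C)[C@@](CC=C(C)C)(C(=O)C(C)C)C(OCC[Si](C)(C)C)=C(C)C2=O | intermediate
33 | dienylketene from 32 (isomer that closes) | O=C=C(C(O[Si](C)(C)C(C)(C)C)=C(C)C)/C(O[Si](C(C)C)(C(C)C)C(C)C)=C(CC=C(C)C)\C(O[Si](C(C)C)(C(C)C)C(C)C)=C\CC2=C(OCC[Si](C)(C)C)[C@@](CC=C(C)C)(C(=O)C(C)C)C(OCC[Si](C)(C)C)=C(C)C2=O | intermediate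
34 | cyclohexa-2,4-dienone tautomer of 35 | O=C1C(C(O[Si](C)(C)C(C)(C)C)=C(C)C)=C(O[Si](C(C)C)(C(C)C)C(C)C)C(CC=C(C)C)=C(O[Si](C(C)C)(C(C)C)C(C)C)C1CC2=C(OCC[Si](C)(C)C)[C@@](CC=C(C)C)(C(=O)C(C)C)C(OCC[Si](C)(C)C)=C(C)C2=O | intermediate
35 | ring-B phenol bridged to RA | Oc1c(C(O[Si](C)(C)C(C)(C)C)=C(C)C)c(O[Si](C(C)C)(C(C)C)C(C)C)c(CC=C(C)C)c(O[Si](C(C)C)(C(C)C)C(C)C)c1CC2=C(OCC[Si](C)(C)C)[C@@](CC=C(C)C)(C(=O)C(C)C)C(OCC[Si](C)(C)C)=C(C)C2=O | intermediate
36 | CNP0191741.1 | CC(C)=CCc1c(O)c(CC2=C(O)[C@@](CC=C(C)C)(C(=O)C(C)C)C(O)=C(C)C2=O)c(O)c(C(=O)C(C)C)c1O | target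

## Step count

- Total steps: 17
- Longest linear sequence: 12 (steps 1 to 9, then 15, 16 and 17)

## Steps most likely to fail

**Step 16.**
- What may go wrong: the hindered alkyne 27 may capture the fully substituted vinylketene 31 more slowly than the ketene dimerises or esterifies the phenol already formed.
- The fallback sets out from 30 and returns at 36. It takes the acyl carbon out of the alkyne and installs it after the ring is built.
- 2-(Trimethylsilyl)ethanol, KH and trichloroethene give (E)-1,2-dichlorovinyl 2-(trimethylsilyl)ethyl ether F1.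
- n-BuLi (elimination, then chlorine-lithium exchange) followed by a proton quench gives [2-(ethynyloxy)ethyl]trimethylsilane F2.
- This unhindered terminal ynol ether is heated with 30 in toluene at 80 to 90 °C and gives the pentasubstituted phenol with C3'-H and free C2'-OH F3.
- F3 is treated with EtMgBr and then 7 in toluene. This is the ortho-coordinated acylation of an aryloxymagnesium bromide, at the only open ortho carbon, and gives the C3' isobutyryl phenol F4.
- Bu4NF buffered with AcOH removes the TIPS and TMSE groups and gives 36.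

**Step 4.**
- What may go wrong: attack at the crowded central carbon of anion 8 may be so slow that proton abstraction from the acid chloride, or acylation at the open terminus of the pentadienyl anion, takes over.
- The fallback sets out from 2 and returns at 9. It reverses the order of the two C4 substituents.
- Birch reduction of 2 gives 2-methyl-1,5-bis(TMSE-oxy)cyclohexa-1,4-diene F5.
- s-BuLi and then isobutyraldehyde give the secondary carbinol F6.
- Buffered Dess-Martin oxidation gives the 1-acylcyclohexa-2,5-diene F7.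
- KN(SiMe3)2 and prenyl bromide 3 alkylate its enolate at C4, as in Birch reductive alkylations, and give 9.

**Step 15.**
- What may go wrong: amine-promoted self-condensation of the monoalkylketene 29 may outrun its capture by the internal siloxyalkyne.
- The fallback sets out from 13 and returns at 30 through 29. It changes the ketene source to an amine-free Wolff rearrangement.
- Negishi coupling of 13 with (2-ethoxy-2-oxoethyl)zinc bromide gives ethyl 2-(RA)acetate F8.
- Me3SnOH gives 2-(RA)acetic acid F9.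
- The chloroenamine of step 15 gives 2-(RA)acetyl chloride F10.
- Diazomethane gives the diazoketone 1-diazo-3-(RA)propan-2-one F11 (Arndt-Eistert sequence).
- Irradiation at 405 nm, where the dienone does not absorb, in toluene with 21 (3 equiv) releases 29 slowly, and 29 is trapped as 30.

## Further compounds

F1 | step 16 | (E)-1,2-dichlorovinyl 2-(trimethylsilyl)ethyl ether | Cl/C=C(/Cl)OCC[Si](C)(C)C
F2 | step 16 | [2-(ethynyloxy)ethyl]trimethylsilane | C#COCC[Si](C)(C)C
F3 | step 16 | pentasubstituted phenol (C2' OH, C3' H, C4' O-TMSE, C5' prenyl, C6' OTIPS, C1' CH2-RA) | Oc1cc(OCC[Si](C)(C)C)c(CC=C(C)C)c(O[Si](C(C)C)(C(C)C)C(C)C)c1CC2=C(OCC[Si](C)(C)C)[C@@](CC=C(C)C)(C(=O)C(C)C)C(OCC[Si](C)(C)C)=C(C)C2=O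
F4 | step 16 | C3' isobutyryl derivative of F3 | CC(C)C(=O)c1c(O)c(CC2=C(OCC[Si](C)(C)C)[C@@](CC=C(C)C)(C(=O)C(C)C)C(OCC[Si](C)(C)C)=C(C)C2=O)c(O[Si](C(C)C)(C(C)C)C(C)C)c(CC=C(C)C)c1OCC[Si](C)(C)C
F5 | step 4 | 2-methyl-1,5-bis(TMSE-oxy)cyclohexa-1,4-diene | CC1=C(OCC[Si](C)(C)C)CC(OCC[Si](C)(C)C)=CC1
F6 | step 4 | 1-[3-methyl-2,6-bis(TMSE-oxy)cyclohexa-2,5-dien-1-yl]-2-methylpropan-1-ol (racemic, diastereomer mixture) | CC1=C(OCC[Si](C)(C)C)C(C(O)C(C)C)C(OCC[Si](C)(C)C)=CC1
F7 | step 4 | rac-1-[3-methyl-2,6-bis(TMSE-oxy)cyclohexa-2,5-dien-1-yl]-2-methylpropan-1-one | CC1=C(OCC[Si](C)(C)C)C(C(=O)C(C)C)C(OCC[Si](C)(C)C)=CC1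
F8 | step 15 | ethyl 2-(RA)acetate | CCOC(=O)CC1=C(OCC[Si](C)(C)C)[C@@](CC=C(C)C)(C(=O)C(C)C)C(OCC[Si](C)(C)C)=C(C)C1=O
F9 | step 15 | 2-(RA)acetic acid | OC(=O)CC1=C(OCC[Si](C)(C)C)[C@@](CC=C(C)C)(C(=O)C(C)C)C(OCC[Si](C)(C)C)=C(C)C1=O
F10 | step 15 | 2-(RA)acetyl chloride | ClC(=O)CC1=C(OCC[Si](C)(C)C)[C@@](CC=C(C)C)(C(=O)C(C)C)C(OCC[Si](C)(C)C)=C(C)C1=O
F11 | step 15 | 1-diazo-3-(RA)propan-2-one | [N-]=[N+]=CC(=O)CC1=C(OCC[Si](C)(C)C)[C@@](CC=C(C)C)(C(=O)C(C)C)C(OCC[Si](C)(C)C)=C(C)C1=O
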